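The cyclohex‑2‑enone ring (C1 ketone, C2 bearing CH2OH, C3 =CH, C4 isobutyrate, C5 isopropyl, C6 hydroxytiglate) is cut at C2=C3 and C5–C6 into a ketone with its two α‑carbons (a 1,3‑bis‑nucleophile) and a C3–C5 enal. One amine‑catalysed operation should join them: iminium‑controlled Michael addition of the ester‑activated C6 of an acyl ylide to (E)‑4‑methylpent‑2‑enal sets C5, and the ylide carbon C2 then closes the ring by intramolecular Wittig olefination. The precursor is an open‑chain α‑acyloxy‑β‑keto ester phosphorane; its tert‑butyl ester later blocks α′‑enolisation, so the C4 oxygen enters by γ‑hydroxylation and Mitsunobu inversion, and is excised last.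

Key step: step 6

Remark: the acyloxy‑bearing carbon (C2 of 7, 8, 9 and 11; ring C1 of 12 to 18) is carried as an epimer mixture that converges in step 10, so its configuration is left open in those SMILES. "TBSO‑tigloyl" stands for (2E)‑4‑[(tert‑butyldimethylsilyl)oxy]‑2‑methylbut‑2‑enoyl.

Step 1
Reactants: 1 2‑[(tert‑butyldimethylsilyl)oxy]acetaldehyde; 2 ethyl 2‑(triphenyl‑λ5‑phosphanylidene)propanoate
Product: 3 ethyl (2E)‑4‑[(tert‑butyldimethylsilyl)oxy]‑2‑methylbut‑2‑enoate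
Conditions: CH2Cl2, rt
Reagents that add atoms: none
Why: Wittig olefination with a stabilised α‑methyl ylide should give the E trisubstituted enoate (ester trans to CH2OTBS) through the usual thermodynamic preference of stabilised ylides.

Step 2
Reactants: 3 ethyl (2E)‑4‑[(tert‑butyldimethylsilyl)oxy]‑2‑methylbut‑2‑enoate
Product: 4 (2E)‑4‑[(tert‑butyldimethylsilyl)oxy]‑2‑methylbut‑2‑enoic acid
Conditions: LiOH·H2O, THF/MeOH/H2O, 0 °C to rt; then 1 M HCl to pH 4, 0 °C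
Reagents that add atoms: lithium hydroxide [Li+].[OH-]
Why: Ester saponification; the primary TBS ether and the E alkene should survive cold hydroxide and a brief mild acidification.

Step 3
Reactants: 5 tert‑butyl 4‑chloro‑3‑oxobutanoate
Product: 6 tert‑butyl 4‑chloro‑2‑diazo‑3‑oxobutanoate
Conditions: p‑ABSA, Et3N, MeCN, 0 °C to rt
Reagents that add atoms: 4‑acetamidobenzenesulfonyl azide CC(=O)Nc1ccc(cc1)S(=O)(=O)N=[N+]=[N-]
Why: Regitz diazo transfer to the active methylene between ketone and ester, which is far more acidic than the chloromethyl group.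

Step 4
Reactants: 6 tert‑butyl 4‑chloro‑2‑diazo‑3‑oxobutanoate; 4 (2E)‑4‑[(tert‑butyldimethylsilyl)oxy]‑2‑methylbut‑2‑enoic acid
Product: 7 tert‑butyl 4‑chloro‑3‑oxo‑2‑(TBSO‑tigloyloxy)butanoate
Conditions: Rh2(OAc)4 (1 mol %), CH2Cl2, 40 °C, slow addition of 6
Reagents that add atoms: none
Why: Rhodium‑carbenoid O–H insertion into the carboxylic acid should outrun cyclopropanation of the electron‑poor trisubstituted alkene; the new stereocentre is racemic and is erased later.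

Step 5
Reactants: 7 tert‑butyl 4‑chloro‑3‑oxo‑2‑(TBSO‑tigloyloxy)butanoate
Product: 9 tert‑butyl 3‑oxo‑2‑(TBSO‑tigloyloxy)‑4‑(triphenyl‑λ5‑phosphanylidene)butanoate, via phosphonium chloride 8 (not isolated)
Conditions: PPh3, THF, 40 °C; then aq. Na2CO3, CH2Cl2, 0 °C
Reagents that add atoms: triphenylphosphine c1ccc(cc1)P(c1ccccc1)c1ccccc1
Why: SN2 quaternisation of the α‑chloroketone and deprotonation is the standard preparation of keto‑stabilised phosphoranes; the ylide is kept at or below rt because α′‑acyloxy acyl ylides attack their own ester carbonyl only on heating.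

Step 6
Reactants: 9 tert‑butyl 3‑oxo‑2‑(TBSO‑tigloyloxy)‑4‑(triphenyl‑λ5‑phosphanylidene)butanoate; 10 (2E)‑4‑methylpent‑2‑enal
Product: 12 tert‑butyl (6R)‑2‑oxo‑6‑(propan‑2‑yl)‑1‑(TBSO‑tigloyloxy)cyclohex‑3‑ene‑1‑carboxylate, via Michael adduct aldehyde 11 (not isolated)
Conditions: (R)‑2‑[diphenyl(trimethylsilyloxy)methyl]pyrrolidine (20 mol %), LiClO4 (30 mol %), DABCO (30 mol %), CHCl3, rt
Reagents that add atoms: none
Why: Condensation of 10 with the (R)‑pyrrolidine gives an E iminium ion with one face blocked by the CPh2(OTMS) group, so the enol of 9 (its C2–H lies between the ester and the acyl‑ylide carbonyl) should add to the β‑carbon from the open face and set C6 of 12 as R; hydrolysis releases aldehyde 11. The ylide carbon of 11 then attacks the aldehyde in a 6‑exo‑trig sense and the oxaphosphetane collapses to the ring C3=C4 bond, which can only be the endocyclic cis alkene. The closest known reaction is the amine‑catalysed Michael/intramolecular Wittig [3+3] annulation of 3‑oxo‑4‑(triphenylphosphoranylidene)butanoates with enals. C1 forms unselectively, which is harmless because the ester on it is removed in step 10. The step needs conjugate addition to outrun direct Wittig olefination of 10; the high C–H acidity of the α‑acyloxy‑β‑keto ester position, iminium activation of the enal and the low reactivity of the keto‑stabilised ylide toward enals at rt should secure this.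

Step 7
Reactants: 12 tert‑butyl (6R)‑2‑oxo‑6‑(propan‑2‑yl)‑1‑(TBSO‑tigloyloxy)cyclohex‑3‑ene‑1‑carboxylate
Product: 14 tert‑butyl (5R,6S)‑5‑hydroxy‑2‑oxo‑6‑(propan‑2‑yl)‑1‑(TBSO‑tigloyloxy)cyclohex‑3‑ene‑1‑carboxylate, via silyl dienol ether 13 (not isolated)
Conditions: TMSOTf, Et3N, CH2Cl2, 0 °C; pentane filtration and concentration; DMDO, acetone/CH2Cl2, −78 to −20 °C; then AcOH, THF/H2O
Reagents that add atoms: dimethyldioxirane CC1(C)OO1
Why: Because C1 is quaternary only γ‑enolisation is possible, and the linear silyl dienol ether should take up oxygen at its terminal carbon (vinylogous Rubottom oxidation) from the face anti to the neighbouring isopropyl group, placing the new 5‑OH trans to isopropyl.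

Step 8
Reactants: 14 tert‑butyl (5R,6S)‑5‑hydroxy‑2‑oxo‑6‑(propan‑2‑yl)‑1‑(TBSO‑tigloyloxy)cyclohex‑3‑ene‑1‑carboxylate; 15 2‑methylpropanoic acid
Product: 16 tert‑butyl (5S,6S)‑5‑[(2‑methylpropanoyl)oxy]‑2‑oxo‑6‑(propan‑2‑yl)‑1‑(TBSO‑tigloyloxy)cyclohex‑3‑ene‑1‑carboxylate
Conditions: PPh3, DIAD, toluene, 0 °C to rt
Reagents that add atoms: none
Why: Mitsunobu esterification displaces the allylic oxyphosphonium by SN2 with inversion, turning the trans alcohol into the isobutyrate cis to isopropyl, as in menthol‑to‑neomenthyl inversions.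

Step 9
Reactants: 16 tert‑butyl (5S,6S)‑5‑[(2‑methylpropanoyl)oxy]‑2‑oxo‑6‑(propan‑2‑yl)‑1‑(TBSO‑tigloyloxy)cyclohex‑3‑ene‑1‑carboxylate
Product: 17 tert‑butyl (5S,6S)‑3‑(hydroxymethyl)‑5‑[(2‑methylpropanoyl)oxy]‑2‑oxo‑6‑(propan‑2‑yl)‑1‑(TBSO‑tigloyloxy)cyclohex‑3‑ene‑1‑carboxylate
Conditions: 37 % aq. HCHO, imidazole, THF/aq. NaHCO3, rt
Reagents that add atoms: formaldehyde C=O
Why: Morita–Baylis–Hillman hydroxymethylation: reversible addition of imidazole to C4 gives an enolate that traps formaldehyde at C3 and then expels imidazole; C1 is quaternary, so no α′‑enolate chemistry competes, and no stereocentre is created.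

Step 10
Reactants: 17 tert‑butyl (5S,6S)‑3‑(hydroxymethyl)‑5‑[(2‑methylpropanoyl)oxy]‑2‑oxo‑6‑(propan‑2‑yl)‑1‑(TBSO‑tigloyloxy)cyclohex‑3‑ene‑1‑carboxylate
Product: 19 (1R,5S,6S)‑3‑(hydroxymethyl)‑5‑[(2‑methylpropanoyl)oxy]‑2‑oxo‑6‑(propan‑2‑yl)cyclohex‑3‑en‑1‑yl (2E)‑4‑hydroxy‑2‑methylbut‑2‑enoate, via beta‑keto acid 18 (not isolated)
Conditions: TFA/H2O (9:1), CH2Cl2, 0 °C to rt; then Et3N (0.2 equiv), CH2Cl2, rt
Reagents that add atoms: none
Why: Acidolysis should remove the tert‑butyl ester and the TBS ether, the β‑keto acid loses CO2, and C1 is then set by enol/keto equilibration under thermodynamic control, which should favour the acyloxy group trans to isopropyl because the cis epimer needs either a 1,3‑diaxial clash with the C5 isobutyrate or an axial isopropyl group.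

Compound list
1 | 2‑[(tert‑butyldimethylsilyl)oxy]acetaldehyde | O=CCO[Si](C)(C)C(C)(C)C | starting material
2 | ethyl 2‑(triphenyl‑λ5‑phosphanylidene)propanoate | CCOC(=O)C(C)=P(c1ccccc1)(c1ccccc1)c1ccccc1 | starting material
3 | ethyl (2E)‑4‑[(tert‑butyldimethylsilyl)oxy]‑2‑methylbut‑2‑enoate | C/C(=C\CO[Si](C)(C)C(C)(C)C)C(=O)OCC | intermediate
4 | (2E)‑4‑[(tert‑butyldimethylsilyl)oxy]‑2‑methylbut‑2‑enoic acid | C/C(=C\CO[Si](C)(C)C(C)(C)C)C(=O)O | intermediate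
5 | tert‑butyl 4‑chloro‑3‑oxobutanoate | CC(C)(C)OC(=O)CC(=O)CCl | starting material
6 | tert‑butyl 4‑chloro‑2‑diazo‑3‑oxobutanoate | CC(C)(C)OC(=O)C(=[N+]=[N-])C(=O)CCl | intermediate
7 | tert‑butyl 4‑chloro‑3‑oxo‑2‑(TBSO‑tigloyloxy)butanoate (racemic) | C/C(=C\CO[Si](C)(C)C(C)(C)C)C(=O)OC(C(=O)CCl)C(=O)OC(C)(C)C | intermediate
8 | [4‑tert‑butoxy‑2,4‑dioxo‑3‑(TBSO‑tigloyloxy)butyl]triphenylphosphonium chloride (racemic) | C/C(=C\CO[Si](C)(C)C(C)(C)C)C(=O)OC(C(=O)C[P+](c1ccccc1)(c1ccccc1)c1ccccc1)C(=O)OC(C)(C)C.[Cl-] | intermediate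
9 | tert‑butyl 3‑oxo‑2‑(TBSO‑tigloyloxy)‑4‑(triphenyl‑λ5‑phosphanylidene)butanoate (racemic) | C/C(=C\CO[Si](C)(C)C(C)(C)C)C(=O)OC(C(=O)C=P(c1ccccc1)(c1ccccc1)c1ccccc1)C(=O)OC(C)(C)C | intermediate
10 | (2E)‑4‑methylpent‑2‑enal | CC(C)/C=C/C=O | starting material
11 | tert‑butyl (3R)‑5‑oxo‑3‑(propan‑2‑yl)‑2‑(TBSO‑tigloyloxy)‑2‑[(triphenyl‑λ5‑phosphanylidene)acetyl]pentanoate (C2 epimers) | C/C(=C\CO[Si](C)(C)C(C)(C)C)C(=O)OC(C(=O)C=P(c1ccccc1)(c1ccccc1)c1ccccc1)(C(=O)OC(C)(C)C)[C@@H](C(C)C)CC=O | intermediate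
12 | tert‑butyl (6R)‑2‑oxo‑6‑(propan‑2‑yl)‑1‑(TBSO‑tigloyloxy)cyclohex‑3‑ene‑1‑carboxylate (C1 epimers) | C/C(=C\CO[Si](C)(C)C(C)(C)C)C(=O)OC1(C(=O)OC(C)(C)C)C(=O)C=CC[C@@H]1C(C)C | intermediate
13 | tert‑butyl (6S)‑6‑(propan‑2‑yl)‑1‑(TBSO‑tigloyloxy)‑2‑[(trimethylsilyl)oxy]cyclohexa‑2,4‑diene‑1‑carboxylate (C1 epimers) | C/C(=C\CO[Si](C)(C)C(C)(C)C)C(=O)OC1(C(=O)OC(C)(C)C)C(O[Si](C)(C)C)=CC=C[C@@H]1C(C)C | intermediate
14 | tert‑butyl (5R,6S)‑5‑hydroxy‑2‑oxo‑6‑(propan‑2‑yl)‑1‑(TBSO‑tigloyloxy)cyclohex‑3‑ene‑1‑carboxylate (OH trans to isopropyl; C1 epimers) | C/C(=C\CO[Si](C)(C)C(C)(C)C)C(=O)OC1(C(=O)OC(C)(C)C)C(=O)C=C[C@@H](O)[C@@H]1C(C)C | intermediate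
15 | 2‑methylpropanoic acid | CC(C)C(=O)O | starting material
16 | tert‑butyl (5S,6S)‑5‑[(2‑methylpropanoyl)oxy]‑2‑oxo‑6‑(propan‑2‑yl)‑1‑(TBSO‑tigloyloxy)cyclohex‑3‑ene‑1‑carboxylate (ester cis to isopropyl; C1 epimers) | C/C(=C\CO[Si](C)(C)C(C)(C)C)C(=O)OC1(C(=O)OC(C)(C)C)C(=O)C=C[C@H](OC(=O)C(C)C)[C@@H]1C(C)C | intermediate
17 | tert‑butyl (5S,6S)‑3‑(hydroxymethyl)‑5‑[(2‑methylpropanoyl)oxy]‑2‑oxo‑6‑(propan‑2‑yl)‑1‑(TBSO‑tigloyloxy)cyclohex‑3‑ene‑1‑carboxylate (C1 epimers) | C/C(=C\CO[Si](C)(C)C(C)(C)C)C(=O)OC1(C(=O)OC(C)(C)C)C(=O)C(CO)=C[C@H](OC(=O)C(C)C)[C@@H]1C(C)C | intermediate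
18 | (5S,6S)‑1‑{[(2E)‑4‑hydroxy‑2‑methylbut‑2‑enoyl]oxy}‑3‑(hydroxymethyl)‑5‑[(2‑methylpropanoyl)oxy]‑2‑oxo‑6‑(propan‑2‑yl)cyclohex‑3‑ene‑1‑carboxylic acid (C1 epimers) | C/C(=C\CO)C(=O)OC1(C(=O)O)C(=O)C(CO)=C[C@H](OC(=O)C(C)C)[C@@H]1C(C)C | intermediate
19 | (1R,5S,6S)‑3‑(hydroxymethyl)‑5‑[(2‑methylpropanoyl)oxy]‑2‑oxo‑6‑(propan‑2‑yl)cyclohex‑3‑en‑1‑yl (2E)‑4‑hydroxy‑2‑methylbut‑2‑enoate | C/C(=C\CO)C(=O)O[C@H]1C(=O)C(CO)=C[C@H](OC(=O)C(C)C)[C@@H]1C(C)C | target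

Total step count: 10. Longest linear sequence: 9 steps (1, 2, 4, 5, 6, 7, 8, 9, 10).

Steps most likely to fail

Step 6. The hindered tertiary carbon acid may add too slowly, so that direct Wittig olefination of the enal and retro‑Michael erosion of enantiopurity compete. The fallback introduces the C1 oxygen after the annulation and sets out from 5. Quaternisation with PPh3 should give (4‑tert‑butoxy‑2,4‑dioxobutyl)triphenylphosphonium chloride F1, and aqueous Na2CO3 then gives tert‑butyl 3‑oxo‑4‑(triphenyl‑λ5‑phosphanylidene)butanoate F2, the unsubstituted donor for which this annulation is established. With 10 under the step 6 catalyst system it should pass through tert‑butyl (3R)‑5‑oxo‑3‑(propan‑2‑yl)‑2‑[(triphenyl‑λ5‑phosphanylidene)acetyl]pentanoate F3 to tert‑butyl (6R)‑2‑oxo‑6‑(propan‑2‑yl)cyclohex‑3‑ene‑1‑carboxylate F4. Oxidation of the β‑keto ester enol with DMDO should give tert‑butyl (6R)‑1‑hydroxy‑2‑oxo‑6‑(propan‑2‑yl)cyclohex‑3‑ene‑1‑carboxylate F5, and Yamaguchi esterification with 4 (2,4,6‑trichlorobenzoyl chloride, Et3N, DMAP) comes back to the route at 12.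

Step 7. Oxygen transfer may occur at the enol‑ether double bond (α‑hydroxylation) instead of the diene terminus, or with poor facial selectivity. The fallback replaces oxygenation by halogenation and displacement and sets out from 13. NBS in THF at −78 °C, which attacks silyl dienol ethers at the terminal carbon, should give tert‑butyl (5R,6R)‑5‑bromo‑2‑oxo‑6‑(propan‑2‑yl)‑1‑(TBSO‑tigloyloxy)cyclohex‑3‑ene‑1‑carboxylate F6 with bromine trans to isopropyl. SN2 displacement with caesium 2‑methylpropanoate (from 15 and Cs2CO3, DMF, rt) inverts C5 and comes back at 16, bypassing 14 and step 8.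

Step 8. The activated allylic alcohol may eliminate, or substitution may proceed with allylic transposition or partial retention at the hindered C5, instead of clean inversion. The fallback corrects C5 by oxidation and reduction and sets out from 14. Dess–Martin oxidation should give tert‑butyl (6R)‑2,5‑dioxo‑6‑(propan‑2‑yl)‑1‑(TBSO‑tigloyloxy)cyclohex‑3‑ene‑1‑carboxylate F7, handled cold and base‑free because C6 is now enolisable. DIBAL‑H at −78 °C should reduce the less hindered C5 carbonyl in a 1,2 sense (the C2 carbonyl is shielded by the quaternary C1), with hydride approaching anti to isopropyl, to give tert‑butyl (5S,6S)‑5‑hydroxy‑2‑oxo‑6‑(propan‑2‑yl)‑1‑(TBSO‑tigloyloxy)cyclohex‑3‑ene‑1‑carboxylate F8. Acylation with 2‑methylpropanoyl chloride, pyridine and DMAP comes back at 16.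

Further compounds
F1 | step 6 | (4‑tert‑butoxy‑2,4‑dioxobutyl)triphenylphosphonium chloride | CC(C)(C)OC(=O)CC(=O)C[P+](c1ccccc1)(c1ccccc1)c1ccccc1.[Cl-]
F2 | step 6 | tert‑butyl 3‑oxo‑4‑(triphenyl‑λ5‑phosphanylidene)butanoate | CC(C)(C)OC(=O)CC(=O)C=P(c1ccccc1)(c1ccccc1)c1ccccc1
F3 | step 6 | tert‑butyl (3R)‑5‑oxo‑3‑(propan‑2‑yl)‑2‑[(triphenyl‑λ5‑phosphanylidene)acetyl]pentanoate | CC(C)(C)OC(=O)C(C(=O)C=P(c1ccccc1)(c1ccccc1)c1ccccc1)[C@@H](C(C)C)CC=O
F4 | step 6 | tert‑butyl (6R)‑2‑oxo‑6‑(propan‑2‑yl)cyclohex‑3‑ene‑1‑carboxylate | CC(C)(C)OC(=O)C1C(=O)C=CC[C@@H]1C(C)C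
F5 | step 6 | tert‑butyl (6R)‑1‑hydroxy‑2‑oxo‑6‑(propan‑2‑yl)cyclohex‑3‑ene‑1‑carboxylate | CC(C)(C)OC(=O)C1(O)C(=O)C=CC[C@@H]1C(C)C
F6 | step 7 | tert‑butyl (5R,6R)‑5‑bromo‑2‑oxo‑6‑(propan‑2‑yl)‑1‑(TBSO‑tigloyloxy)cyclohex‑3‑ene‑1‑carboxylate | C/C(=C\CO[Si](C)(C)C(C)(C)C)C(=O)OC1(C(=O)OC(C)(C)C)C(=O)C=C[C@@H](Br)[C@@H]1C(C)C
F7 | step 8 | tert‑butyl (6R)‑2,5‑dioxo‑6‑(propan‑2‑yl)‑1‑(TBSO‑tigloyloxy)cyclohex‑3‑ene‑1‑carboxylate | C/C(=C\CO[Si](C)(C)C(C)(C)C)C(=O)OC1(C(=O)OC(C)(C)C)C(=O)C=CC(=O)[C@@H]1C(C)C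
F8 | step 8 | tert‑butyl (5S,6S)‑5‑hydroxy‑2‑oxo‑6‑(propan‑2‑yl)‑1‑(TBSO‑tigloyloxy)cyclohex‑3‑ene‑1‑carboxylate | C/C(=C\CO[Si](C)(C)C(C)(C)C)C(=O)OC1(C(=O)OC(C)(C)C)C(=O)C=C[C@H](O)[C@@H]1C(C)C
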